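**Retrosynthetic overview**
- Numbering: C1 (allyl bridgehead), C2=C3 (OMe on C3), C4 (carbinol), C5 (OMe bridgehead), C6 (aryl), C7 (methyl), C8 (bridging C=O). Ring A is the guaiacyl ring and ring B is the six-membered ring C1–C2–C3–C4–C5–C8.
- Feature: with C4 at the ketone level, C5 lies between the C4 and C8 carbonyl carbons, so it is a 1,3-dicarbonyl nucleophile. C6 is benzylic to a para-hydroxyaryl ring, so it is a latent para-quinone methide carbon, tied to C5 through C8–C1–C7.
- Disconnections: (a) C4–OH from C4=O by 1,2-reduction; (b) C5–C6 by oxidative quinone methide cyclisation of a 6-allyl-6-alkyl-3-hydroxycyclohexadienone; (c) C1–allyl by dearomative allylation of a 4-alkylresorcinol.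
- Further back: (d) the C8 oxygen by ring B bromination and borylation–oxidation; (e) C7 by asymmetric hydrogenation of a geometrically pure E-1,2-diarylpropene made by Suzuki–Miyaura coupling.
- Ring order: ring B enters as an arene and is dearomatised in step 10. The five-membered ring C1–C7–C6–C5–C8 is closed in step 12.

Key step: step 12

Assumption: the sense of induction of the chiral ligands in steps 6 and 10 is carried over from the closest model substrates; if a first run shows the opposite sense, the equally available mirror-image ligand is used and nothing else changes.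

**Step 1**
Reactants: 1 4-bromo-2-methoxyphenol
Product: 2 (4-bromo-2-methoxyphenoxy)triisopropylsilane
Conditions: TIPSCl, imidazole, DMF, rt
Reagents that add atoms: triisopropylsilyl chloride, CC(C)[Si](Cl)(C(C)C)C(C)C
Why: Imidazole-promoted silyl ether formation masks the ring A hydroxyl with a group that survives organometallic reagents, base and hydrogenation and can later be removed with fluoride beside an allyl group.

**Step 2**
Reactants: 2 (4-bromo-2-methoxyphenoxy)triisopropylsilane; 3 prop-1-ynylmagnesium bromide
Product: 5 triisopropyl[2-methoxy-4-(prop-1-yn-1-yl)phenoxy]silane, via prop-1-ynylzinc bromide 4 (not isolated)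
Conditions: 3, ZnBr2, THF, 0 °C; then 2, Pd(OAc)2 (2 mol %), SPhos (4 mol %), 60 °C
Reagents that add atoms: zinc dibromide, Br[Zn]Br (zinc and bromine stay only in 4)
Why: Negishi coupling, in which the alkynylzinc 4 transfers the propynyl group to the arylpalladium species and the electron-rich biarylphosphine eases oxidative addition into the electron-rich aryl bromide.

**Step 3**
Reactants: 5 triisopropyl[2-methoxy-4-(prop-1-yn-1-yl)phenoxy]silane
Product: 6 (Z)-triisopropyl{2-methoxy-4-[2-(4,4,5,5-tetramethyl-1,3,2-dioxaborolan-2-yl)prop-1-en-1-yl]phenoxy}silane (aryl cis to methyl, boron cis to the vinyl hydrogen)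
Conditions: B2pin2, CuCl (5 mol %), NaOtBu (10 mol %), P(4-MeC6H4)3 (6 mol %), MeOH (2 equiv), THF, rt
Reagents that add atoms: bis(pinacolato)diboron, CC1(C)OB(OC1(C)C)B1OC(C)(C)C(C)(C)O1
Why: Copper-catalysed borylcupration–protonation of an aryl alkyl alkyne adds syn, with copper at the aryl-bearing carbon and boron at the methyl-bearing carbon, and methanol cleaves the C–Cu bond with retention, which fixes the alkene geometry.

**Step 4**
Reactants: 7 4-bromo-2,6-dimethoxyphenol
Product: 8 2-(benzyloxy)-5-bromo-1,3-dimethoxybenzene
Conditions: BnBr, K2CO3, DMF, rt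
Reagents that add atoms: benzyl bromide, BrCc1ccccc1
Why: Williamson ether synthesis protects O4 with a group that withstands NBS and n-BuLi and is removed by hydrogenolysis before the allyl group is present.

**Step 5**
Reactants: 6 (Z)-alkenylboronate; 8 2-(benzyloxy)-5-bromo-1,3-dimethoxybenzene
Product: 9 (E)-{4-[2-(4-benzyloxy-3,5-dimethoxyphenyl)prop-1-en-1-yl]-2-methoxyphenoxy}triisopropylsilane (the two aryl groups trans)
Conditions: Pd(OAc)2 (2 mol %), SPhos (4 mol %), K3PO4, degassed toluene/H2O, 60 °C
Reagents that add atoms: none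
Why: Suzuki–Miyaura coupling proceeds with retention at the alkenyl carbon and should give only the E alkene, which matters because E and Z isomers would be hydrogenated to opposite configurations at C7.

**Step 6**
Reactants: 9 (E)-1,2-diarylpropene
Product: 10 (R)-{4-[2-(4-benzyloxy-3,5-dimethoxyphenyl)propyl]-2-methoxyphenoxy}triisopropylsilane
Conditions: [Ir(cod)(L)]BArF (1 mol %; L = (S)-4-tert-butyl-2-[2-(di-o-tolylphosphanyl)phenyl]-4,5-dihydrooxazole, BArF = B[3,5-(CF3)2C6H3]4), H2 (50 bar), CH2Cl2, rt
Reagents that add atoms: none
Why: Iridium-catalysed asymmetric hydrogenation of an unfunctionalised trisubstituted alkene, for which E-1,2-diarylpropenes without ortho substituents are the standard substrates; the phosphine–oxazoline ligand selects the alkene face and sets C7 as R, and benzyl and silyl ethers are left alone.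

**Step 7**
Reactants: 10 (R)-diarylpropane
Product: 11 (R)-{4-[2-(4-benzyloxy-2-bromo-3,5-dimethoxyphenyl)propyl]-2-methoxyphenoxy}triisopropylsilane
Conditions: NBS (1.0 equiv), MeCN, −20 to 0 °C, dark
Reagents that add atoms: N-bromosuccinimide, O=C1CCC(=O)N1Br
Why: Electrophilic aromatic bromination should choose ring B, because its free positions are ortho to one methoxy group and para to the other whereas the best ring A position has only one para methoxy group, and the two ring B positions are equivalent by rotation about C1–C7, so one monobromide is expected.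

**Step 8**
Reactants: 11 (R)-aryl bromide
Product: 14 (R)-3-(benzyloxy)-2,4-dimethoxy-6-{1-[3-methoxy-4-(triisopropylsilyloxy)phenyl]propan-2-yl}phenol, via aryllithium 12 (not isolated), via dimethyl arylboronate 13 (not isolated)
Conditions: n-BuLi, THF, −78 °C; B(OMe)3, −78 °C to rt; AcOH, 30 % H2O2, 0 °C to rt
Reagents that add atoms: n-butyllithium, [Li]CCCC (lithium in 12); trimethyl borate, COB(OC)OC (boron and two methoxy groups in 13); hydrogen peroxide, OO (the new oxygen of 14)
Why: Bromine–lithium exchange, borylation and boronate oxidation (1,2-aryl shift from boron to oxygen) replace bromine by hydroxyl at the same carbon and so place the C8 oxygen without touching C7.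

**Step 9**
Reactants: 14 (R)-monobenzylated phenol
Product: 15 (R)-2,4-dimethoxy-6-{1-[3-methoxy-4-(triisopropylsilyloxy)phenyl]propan-2-yl}benzene-1,3-diol
Conditions: H2 (1 atm), Pd/C (10 %), EtOAc, rt; handled under argon
Reagents that add atoms: none
Why: Hydrogenolysis of the aryl benzyl ether frees O4 while no alkene is yet present, and the silyl ether on ring A stays.

**Step 10**
Reactants: 15 (R)-4-alkylresorcinol; 16 allyl methyl carbonate
Product: 17 (6R)-6-allyl-3-hydroxy-2,4-dimethoxy-6-{(2R)-1-[3-methoxy-4-(triisopropylsilyloxy)phenyl]propan-2-yl}cyclohexa-2,4-dien-1-one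
Conditions: Pd2(dba)3·CHCl3 (2.5 mol %), (1R,2R)-N,N'-bis[2-(diphenylphosphanyl)benzoyl]cyclohexane-1,2-diamine (7.5 mol %), Cs2CO3 (2.2 equiv), 16 (1.0 equiv, slow addition), degassed 1,4-dioxane, rt; pH 4 buffer work-up
Reagents that add atoms: none
Why: Proposed new method: zerovalent palladium ionises 16 to a cationic π-allylpalladium complex, and the caesium phenoxide of 15 attacks it from outside the coordination sphere through C1, the only ring carbon ortho or para to both oxygens that carries alkyl instead of methoxy. The product is a stabilised 1,3-diketonate, a weaker nucleophile than the remaining phenoxide, and any O-allyl vinylogous ester can re-ionise. C1 is set as R by the chiral pocket of the diphosphine, which overrides the weak bias of C7. The closest known reaction types are the Pd-catalysed intermolecular asymmetric allylic dearomatisation of 1-substituted 2-naphthols with this ligand class and the achiral Pd-catalysed C-allylative dearomatisation of 4-alkyl-3,5-dimethoxyphenols (Tsuji–Trost allylation).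

**Step 11**
Reactants: 17 silyl-protected allyl dienone
Product: 18 (6R)-6-allyl-3-hydroxy-6-[(2R)-1-(4-hydroxy-3-methoxyphenyl)propan-2-yl]-2,4-dimethoxycyclohexa-2,4-dien-1-one
Conditions: TBAF, AcOH, THF, 0 °C
Reagents that add atoms: none
Why: Fluoride-induced cleavage of the aryl silyl ether, buffered with acetic acid so that neither phenoxide nor enolate builds up, leaves the allyl group, the enol ether and both stereocentres untouched.

**Step 12**
Reactants: 18 free guaiacol vinylogous acid
Product: 20 (1R,5S,6S,7R)-1-allyl-6-(4-hydroxy-3-methoxyphenyl)-3,5-dimethoxy-7-methylbicyclo[3.2.1]oct-2-ene-4,8-dione, via para-quinone methide 19 (not isolated)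
Conditions: Ag2O (2 equiv), 4 Å MS, CH2Cl2 (0.01 M), 0 °C to rt, dark, argon; filtration through Celite
Reagents that add atoms: none
Why: Ag2O removes two electrons and two protons from the 4-alkylguaiacol of 18, the only phenol left now that ring B is dearomatised, and gives the para-quinone methide 19 with C6 as its soft exocyclic electrophile. The enolic 1,3-dicarbonyl carbon C5 then adds to C6 in an intramolecular 1,6-conjugate addition that rearomatises ring A; the closest known reaction type is the Ag2O oxidation of 4-alkylphenols to para-quinone methides that cyclise onto a tethered beta-dicarbonyl carbon. One ring is closed, the cyclopentane C1–C7–C6–C5–C8, in a 5-(enolexo)-exo-trig mode through the C4 enol, which turns the cyclohexadienone into the bicyclo[3.2.1]octenedione. C5 can be reached only from the ring face that carries the C7 chain, so its configuration follows from C1, and C6 is set by A(1,3) strain in 19, which holds the C7–H in the quinone methide plane so that attack leaves the aryl group trans to the C7 methyl, that is endo and anti to C8. The step needs oxidation at the phenol and not at the enol, secured by the weak guaiacol O–H bond and by the methoxy group on C5 that denies the enol an easy two-electron outlet, and it needs C5 and not O8 as the nucleophile, secured by the chain on C1 standing over the ring face so that C6 lies above the C5 p orbital while O8 lies in the ring plane. Because both closures can reopen to 19, the reaction is run neutral, aprotic and cold under kinetic control and 20 is reduced at once.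

**Step 13**
Reactants: 20 bicyclic enedione
Product: 21 (1R,4S,5R,6S,7R)-1-allyl-4-hydroxy-6-(4-hydroxy-3-methoxyphenyl)-3,5-dimethoxy-7-methylbicyclo[3.2.1]oct-2-en-8-one
Conditions: NaBH4 (1.0 equiv), CeCl3·7H2O (1.2 equiv), MeOH, −78 °C
Reagents that add atoms: none
Why: Luche 1,2-reduction should take the cerium trichloride-activated enone carbonyl C4, which has one fully substituted neighbour, in preference to C8, which has two; the endo aryl group on C6 covers the lower face, so hydride arrives syn to C8 and the hydroxyl ends anti to C8 (4S).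

**Compound list**
1 | 4-bromo-2-methoxyphenol | COc1cc(Br)ccc1O | starting material
2 | (4-bromo-2-methoxyphenoxy)triisopropylsilane | COc1cc(Br)ccc1O[Si](C(C)C)(C(C)C)C(C)C | intermediate
3 | prop-1-ynylmagnesium bromide | CC#C[Mg]Br | starting material
4 | prop-1-ynylzinc bromide | CC#C[Zn]Br | intermediate
5 | triisopropyl[2-methoxy-4-(prop-1-yn-1-yl)phenoxy]silane | CC#Cc1ccc(O[Si](C(C)C)(C(C)C)C(C)C)c(OC)c1 | intermediate
6 | (Z)-alkenyl pinacol boronate | C/C(=C\c1ccc(O[Si](C(C)C)(C(C)C)C(C)C)c(OC)c1)B1OC(C)(C)C(C)(C)O1 | intermediate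
7 | 4-bromo-2,6-dimethoxyphenol | COc1cc(Br)cc(OC)c1O | starting material
8 | 2-(benzyloxy)-5-bromo-1,3-dimethoxybenzene | COc1cc(Br)cc(OC)c1OCc1ccccc1 | intermediate
9 | (E)-1,2-diarylpropene | C/C(=C\c1ccc(O[Si](C(C)C)(C(C)C)C(C)C)c(OC)c1)c1cc(OC)c(OCc2ccccc2)c(OC)c1 | intermediate
10 | (R)-diarylpropane | C[C@H](Cc1ccc(O[Si](C(C)C)(C(C)C)C(C)C)c(OC)c1)c1cc(OC)c(OCc2ccccc2)c(OC)c1 | intermediate
11 | (R)-ring B bromide | C[C@H](Cc1ccc(O[Si](C(C)C)(C(C)C)C(C)C)c(OC)c1)c1cc(OC)c(OCc2ccccc2)c(OC)c1Br | intermediate
12 | (R)-aryllithium | C[C@H](Cc1ccc(O[Si](C(C)C)(C(C)C)C(C)C)c(OC)c1)c1cc(OC)c(OCc2ccccc2)c(OC)c1[Li] | intermediate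
13 | (R)-dimethyl arylboronate | C[C@H](Cc1ccc(O[Si](C(C)C)(C(C)C)C(C)C)c(OC)c1)c1cc(OC)c(OCc2ccccc2)c(OC)c1B(OC)OC | intermediate
14 | (R)-3-(benzyloxy)-2,4-dimethoxy-6-alkylphenol | C[C@H](Cc1ccc(O[Si](C(C)C)(C(C)C)C(C)C)c(OC)c1)c1cc(OC)c(OCc2ccccc2)c(OC)c1O | intermediate
15 | (R)-2,4-dimethoxy-6-alkylbenzene-1,3-diol | C[C@H](Cc1ccc(O[Si](C(C)C)(C(C)C)C(C)C)c(OC)c1)c1cc(OC)c(O)c(OC)c1O | intermediate
16 | allyl methyl carbonate | C=CCOC(=O)OC | starting material
17 | (6R,2'R)-silyl-protected 6-allyl-3-hydroxy-2,4-dimethoxycyclohexadienone | C=CC[C@@]1([C@H](C)Cc2ccc(O[Si](C(C)C)(C(C)C)C(C)C)c(OC)c2)C=C(OC)C(O)=C(OC)C1=O | intermediate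
18 | (6R,2'R)-6-allyl-3-hydroxy-6-[1-(4-hydroxy-3-methoxyphenyl)propan-2-yl]-2,4-dimethoxycyclohexa-2,4-dien-1-one | C=CC[C@@]1([C@H](C)Cc2ccc(O)c(OC)c2)C=C(OC)C(O)=C(OC)C1=O | intermediate
19 | para-quinone methide of 18 | C=CC[C@@]1([C@H](C)C=C2C=CC(=O)C(OC)=C2)C=C(OC)C(O)=C(OC)C1=O | intermediate
20 | (1R,5S,6S,7R)-bicyclo[3.2.1]oct-2-ene-4,8-dione | C=CC[C@@]12C=C(OC)C(=O)[C@@](OC)(C1=O)[C@H](c1ccc(O)c(OC)c1)[C@H]2C | intermediate
21 | (1R,4S,5R,6S,7R)-1-allyl-4-hydroxy-6-(4-hydroxy-3-methoxyphenyl)-3,5-dimethoxy-7-methylbicyclo[3.2.1]oct-2-en-8-one | C=CC[C@@]12C=C(OC)[C@H](O)[C@@](OC)(C1=O)[C@H](c1ccc(O)c(OC)c1)[C@H]2C | target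

**Step count**
Total step count: 13. Longest linear sequence: 12 (steps 1–3 and 5–13).

**Steps most likely to fail**

1. **Step 10.**
   - What may go wrong: allylation at O4 or O8 instead of C1, a second allylation of the product diketonate at C5, or poor facial selectivity at C1 if ligand and C7 are mismatched.
   - Fallback (known chemistry, from 15 back to 17): 15 is converted with LiHMDS (2 equiv) in toluene into its dilithium salt and alkylated with allyl bromide at 0 °C. This is the classical C-alkylative dearomatisation of resorcinolate and phloroglucinolate anions in non-polar media.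
   - Control at C1 then rests only on the substrate. 17 is separated by chromatography from its C1 epimer, the (6S)-allyl dienone F1, and only 17 is carried on.

2. **Step 12.**
   - What may go wrong: closure of 19 through the C8 oxygen instead of C5, or drift from the C-closed to the O-closed isomer by reversible opening.
   - Fallback (from 18 back to 20): the oxidation is run as before and the O-closed product, trans-2-aryl-3-methyl-3a-allyl-5,7-dimethoxy-3,3a-dihydrobenzofuran-6(2H)-one F2, is isolated.
   - F2 is treated with BF3·OEt2 in CH2Cl2 at −78 °C, which breaks the benzylic C6–O8 bond to give a para-hydroxybenzyl cation and enol pair.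
   - Capture at C5 under kinetic control is the closure known from acid-promoted [5+2] cycloadditions of quinone monoketals with propenylbenzenes, and it should give 20.

3. **Step 13.**
   - What may go wrong: hydride attack at the strained bridging ketone C8 instead of, or in addition to, C4, and base-induced reopening of the C5–C6 bond.
   - Fallback (from 20 to 21): both carbonyl groups are reduced with excess NaBH4 in MeOH to the 4,8-diol F3.
   - Ac2O in pyridine acetylates the phenol and the less hindered C4 hydroxyl, but not the C8 hydroxyl between two fully substituted carbons, giving the diacetate F4.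
   - Dess–Martin periodinane restores the C8 ketone in the keto diacetate F5, and K2CO3 in MeOH removes both acetates to give 21.

**Further compounds**
F1 | step 10 | (6S)-epimer of 17 | C=CC[C@]1([C@H](C)Cc2ccc(O[Si](C(C)C)(C(C)C)C(C)C)c(OC)c2)C=C(OC)C(O)=C(OC)C1=O
F2 | step 12 | 3a-allyl-2-(4-hydroxy-3-methoxyphenyl)-5,7-dimethoxy-3-methyl-3,3a-dihydrobenzofuran-6(2H)-one (aryl trans to methyl, methyl cis to allyl) | C=CC[C@@]12C=C(OC)C(=O)C(OC)=C1O[C@H](c1ccc(O)c(OC)c1)[C@H]2C
F3 | step 13 | 4,8-diol of 20 (4-OH anti to C8, 8-OH syn to the C6–C7 bridge) | C=CC[C@@]12C=C(OC)[C@H](O)[C@@](OC)([C@@H]1O)[C@H](c1ccc(O)c(OC)c1)[C@H]2C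
F4 | step 13 | phenol and C4 diacetate of F3 | C=CC[C@@]12C=C(OC)[C@H](OC(C)=O)[C@@](OC)([C@@H]1O)[C@H](c1ccc(OC(C)=O)c(OC)c1)[C@H]2C
F5 | step 13 | diacetate of 21 | C=CC[C@@]12C=C(OC)[C@H](OC(C)=O)[C@@](OC)(C1=O)[C@H](c1ccc(OC(C)=O)c(OC)c1)[C@H]2C
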